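At early times the forms of the catalyst change in seconds and E in minutes: J has a half-life of 1.0 s and E.D 0.58 s (forward rate of step 2 alone), against 2.6 min for E in the maple flask (forward rate of step 1 alone, concentrations held at their charge).

    E + D ⇌ E.D (K1 = 13 M⁻¹, k1 = 1.8 M⁻¹ s⁻¹)
    E.D ⇌ J (K2 = 43, k2 = 1.2 s⁻¹)
    J → D + G (k3 = 0.69 s⁻¹)

all flasks: D 5 mol%
- ash: E 0.050 M; one stirred flow tank at steady state, fed with the mixture as stated, mean residence time 4.0 min
- elm: E 0.050 M (fed, over 3.20 min); a stirred flask in which E is dosed at a steady rate over 3.20 min without added volume, worked up at 4.0 min; time 4.0 min
- maple: E 0.050 M; everything together in a closed stirred flask, run for 4.0 min; time 4.0 min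

- the stated concentrations are those of everything mixed, before any reaction; amounts are the same in each set-up
- the feed brings no volume worth counting
- run time (elm): 4.0 min

* the set-up with the highest amount of G at the outlet or at the end, in percent of the E put in ("none" if the first two lie within 2 percentage points) (ash / elm / maple / none)
* amount of G at the outlet or at the end, in percent of the E put in, ash
* amount of G at the outlet or at the end, in percent of the E put in, elm
* amount of G at the outlet or at the end, in percent of the E put in, maple

So I freeze those forms at steady values (the quasi-steady state) and follow the fraction of E left. E.D goes back at 0.138 s⁻¹ and onward at 1.15 s⁻¹, once J's return is allowed for, so 89.3% of the E that binds goes on to G. Taking D at its charge, E falls pseudo-first-order with 0.00402 s⁻¹, and the run holds 0.964 lifetimes: this is the lifetime count, E's constant times the time.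

I count E lost as G. The closed maple flask leaves exp(−count), which gives 61.9% of G. The ash tank leaves 1/(1+count), which gives 49.1%. In elm, E enters on average at mid-dose and stays 2.40 min, which gives 43.9%.

The forecast gives 56.9% for maple, 46.6% for ash and 39.4% for elm, best maple, all lower than mine, and says “dosing loses most because E arrives late”.

The flask gives 57.2% for maple, 46.3% for ash and 39.0% for elm, best maple. My reckoning ran high by 4.7 percentage points, 2.8 points and 4.9 points.

The E left in maple, 42.4%, reads as 0.858 lifetimes, fewer than my 0.964. Put that reading into the tank rule and ash should leave 53.8% of its E; the ash tank holds 53.2%. Run maple to 40.0 min and my count, with D taken at its charge, comes to 9.64 lifetimes, an estimate that leaves 0.00649% of E, and the flask gives >99.9% of G.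

(All constants are made up, and the outcome is calculated.)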